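**Plan**
- Retrosynthetic cuts, in order: the S–O bonds at O7 and O3'; the C5–O and C7–O bonds of ring A, each traced back to C–F; last, C3–C4 and O1–C8a of the pyranone (ring C).
- Enabling feature: the oxygenated ring A carbons C5, C7 and C8a lie ortho, para and ortho to C4a, which carries the C4 carbonyl. Ring A plus C4 therefore maps onto a 2,4,6-trifluorobenzoyl group whose mirror plane makes the two ortho C–F bonds identical.
- Forward: ring B enters as 3',4'-dihydroxyacetophenone (O4' benzyl, O3' PMB) and ring A as the acid chloride. Ring C is the only ring built, in one pot, by enolate C-acylation and then intramolecular fluoride displacement.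
- Both remaining fluorides are then exchanged for PMB-oxy groups and the three PMB ethers are cleaved. O7 and O3' are sulfated (5-OH is held back by its hydrogen bond to the C4 carbonyl, O4' by benzyl), and benzyl is hydrogenolysed.
- Stereochemistry: the target has no stereocentre, stereogenic double bond or axis, so nothing has to be set or preserved.

Key step: step 3

Remark: the target is drawn as the free bis(hydrogen sulfate). The sulfate esters are therefore carried as sodium salts and protonated on an acidic resin only at the very end, in the cold, because the acid form is prone to slow self-catalysed hydrolysis.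

Step 1
Reactants: 1 3',4'-dihydroxyacetophenone; 2 benzyl bromide
Product: 3 1-[4-(benzyloxy)-3-hydroxyphenyl]ethan-1-one
Conditions: 2 (1.0 equiv), NaHCO3 (1.5 equiv), NaI (cat.), DMF, 40 °C
Reagents that add atoms: none
Why: Williamson etherification under weak-base control: the 4-OH is para to the acetyl group and clearly the more acidic phenol, so hydrogen carbonate ionises it preferentially and one equivalent of halide should alkylate it ahead of the 3-OH, as is well established for 3,4-dihydroxyaryl aldehydes and ketones.

Step 2
Reactants: 3 1-[4-(benzyloxy)-3-hydroxyphenyl]ethan-1-one; 4 4-methoxybenzyl alcohol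
Product: 5 1-{4-(benzyloxy)-3-[(4-methoxybenzyl)oxy]phenyl}ethan-1-one
Conditions: PPh3, DIAD (1.2 equiv each), THF, 0 °C → rt
Reagents that add atoms: none
Why: Mitsunobu etherification of a phenol with a primary benzylic alcohol, run under essentially neutral conditions that touch neither the enolisable methyl ketone nor the benzyl ether, and fed by the same alcohol that step 4 needs.

Step 3
Reactants: 5 1-{4-(benzyloxy)-3-[(4-methoxybenzyl)oxy]phenyl}ethan-1-one; 6 2,4,6-trifluorobenzoyl chloride
Product: 9 2-{4-(benzyloxy)-3-[(4-methoxybenzyl)oxy]phenyl}-5,7-difluoro-4H-chromen-4-one, via lithium ketone enolate 7 (not isolated), via lithium diketonate 8 (not isolated)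
Conditions: LiHMDS (2.2 equiv), THF, −78 °C; 6 (1.0 equiv), −78 → 0 °C; then DMPU, 60 °C; aq. NH4Cl
Reagents that add atoms: none
Why: One equivalent of LiHMDS converts 5 into the lithium enolate 7, which attacks the acid chloride through carbon (Claisen-type C-acylation, C3–C4), and the second equivalent immediately deprotonates the much more acidic 1,3-diketone to the chelated Z-diketonate 8, which blocks a second acylation. On warming in the more dissociating THF–DMPU medium the oxygen on C2 adds to a fluorine-bearing ortho carbon, the charge of the Meisenheimer adduct is spread onto the C4 carbonyl and eased by the two other fluorines, and loss of lithium fluoride forms O1–C8a (intramolecular SNAr). The closest known reaction type is the one-pot acylation/SNAr cyclisation of ketone enolates with 2-fluoro- and polyfluorobenzoyl chlorides, an established entry to chromones, flavones and 4-quinolones. Ring C closes as a six-membered ring by a formally 6-endo-trig addition–elimination, the accepting C4a=C8a bond lying inside the new ring, and no stereocentre is created. The step needs C- over O-acylation, secured by the tightly ion-paired lithium enolate at −78 °C in THF, and a single closure site, secured by the mirror symmetry of the aroyl group (both ortho fluorines give the same flavone) and by the para fluorine being out of reach of the tethered oxygen. Benzyl and PMB ethers are inert to the amide base, and the hindered silylamine by-product is too poor a nucleophile to attack the C–F bonds that remain.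

Step 4
Reactants: 9 2-{4-(benzyloxy)-3-[(4-methoxybenzyl)oxy]phenyl}-5,7-difluoro-4H-chromen-4-one; 4 4-methoxybenzyl alcohol (two molecules are incorporated)
Product: 10 2-{4-(benzyloxy)-3-[(4-methoxybenzyl)oxy]phenyl}-5,7-bis[(4-methoxybenzyl)oxy]-4H-chromen-4-one
Conditions: 4 (2.6 equiv), NaH (2.5 equiv), THF, 0 °C; then 9, DMF, 0 → 60 °C, strictly anhydrous
Reagents that add atoms: none
Why: Twofold SNAr of carbonyl-activated aryl fluorides by an alkoxide: C5–F is ortho and C7–F para to the acyl-bearing C4a, fluoride is the best leaving group for addition–elimination, the first alkoxy group enters meta to the second reaction site and so does not push charge into the second Meisenheimer adduct, and alkoxide addition at C2 is reversible and unproductive as long as hydroxide is excluded.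

Step 5
Reactants: 10 2-{4-(benzyloxy)-3-[(4-methoxybenzyl)oxy]phenyl}-5,7-bis[(4-methoxybenzyl)oxy]-4H-chromen-4-one
Product: 11 2-[4-(benzyloxy)-3-hydroxyphenyl]-5,7-dihydroxy-4H-chromen-4-one (4'-O-benzylluteolin)
Conditions: TFA (10% v/v), anisole (15 equiv), CH2Cl2, 0 °C
Reagents that add atoms: none
Why: Acidolysis of aryl 4-methoxybenzyl ethers (SN1 ionisation) with Friedel–Crafts capture of the 4-methoxybenzyl cation by excess anisole, which should keep the cation away from C6 and C8 of the liberated phloroglucinol ring, while the unsubstituted benzyl ether ionises far more slowly and should survive cold dilute TFA.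

Step 6
Reactants: 11 2-[4-(benzyloxy)-3-hydroxyphenyl]-5,7-dihydroxy-4H-chromen-4-one
Product: 13 disodium 4'-O-benzylluteolin 7,3'-disulfate, via bis(pyridinium) disulfate salt 12 (not isolated)
Conditions: SO3·pyridine (3 equiv), pyridine, rt; aq. NaHCO3 to pH 7–8; C18 or Sephadex LH-20
Reagents that add atoms: sulfur trioxide–pyridine complex, O=S(=O)([O-])[n+]1ccccc1; sodium hydrogen carbonate, [Na+].OC(=O)[O-]
Why: O-sulfation of phenols with a sulfur trioxide–amine complex: the acidic 7-OH and the 3'-OH are the only accessible nucleophiles, because O4' is benzylated and the 5-OH is locked in a six-membered hydrogen bond to the C4 carbonyl and is known across the flavonoid series to resist sulfation at room temperature with a small excess of reagent; the exchange to sodium also removes pyridine, which would otherwise inhibit the palladium catalyst of step 7.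

Step 7
Reactants: 13 disodium 4'-O-benzylluteolin 7,3'-disulfate
Product: 15 luteolin 7,3'-disulfate, via disodium luteolin 7,3'-disulfate 14 (not isolated)
Conditions: H2 (1 atm), 10% Pd/C, MeOH–H2O, rt; filter; sulfonic acid cation-exchange resin (H+ form), H2O, 0–5 °C; freeze-dry
Reagents that add atoms: none
Why: Catalytic hydrogenolysis of an aryl benzyl ether over Pd/C in neutral medium, a standard last step for benzyl-protected flavonoid sulfates that leaves the sulfate monoester anions and the C2=C3 bond alone, followed by cation exchange on a sulfonic acid resin to put protons in place of sodium.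

**Compound list**
1 | 3',4'-dihydroxyacetophenone | CC(=O)c1ccc(O)c(O)c1 | starting material
2 | benzyl bromide | BrCc1ccccc1 | starting material
3 | 1-[4-(benzyloxy)-3-hydroxyphenyl]ethan-1-one | CC(=O)c1ccc(OCc2ccccc2)c(O)c1 | intermediate
4 | 4-methoxybenzyl alcohol | COc1ccc(CO)cc1 | starting material
5 | 1-{4-(benzyloxy)-3-[(4-methoxybenzyl)oxy]phenyl}ethan-1-one | CC(=O)c1ccc(OCc2ccccc2)c(OCc2ccc(OC)cc2)c1 | intermediate
6 | 2,4,6-trifluorobenzoyl chloride | O=C(Cl)c1c(F)cc(F)cc1F | starting material
7 | lithium 1-{4-(benzyloxy)-3-[(4-methoxybenzyl)oxy]phenyl}ethen-1-olate | [Li+].C=C([O-])c1ccc(OCc2ccccc2)c(OCc2ccc(OC)cc2)c1 | intermediate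
8 | lithium (Z)-1-{4-(benzyloxy)-3-[(4-methoxybenzyl)oxy]phenyl}-3-oxo-3-(2,4,6-trifluorophenyl)prop-1-en-1-olate | [Li+].[O-]/C(=C\C(=O)c1c(F)cc(F)cc1F)c1ccc(OCc2ccccc2)c(OCc2ccc(OC)cc2)c1 | intermediate
9 | 2-{4-(benzyloxy)-3-[(4-methoxybenzyl)oxy]phenyl}-5,7-difluoro-4H-chromen-4-one | O=c1cc(-c2ccc(OCc3ccccc3)c(OCc3ccc(OC)cc3)c2)oc2cc(F)cc(F)c12 | intermediate
10 | 2-{4-(benzyloxy)-3-[(4-methoxybenzyl)oxy]phenyl}-5,7-bis[(4-methoxybenzyl)oxy]-4H-chromen-4-one | O=c1cc(-c2ccc(OCc3ccccc3)c(OCc3ccc(OC)cc3)c2)oc2cc(OCc3ccc(OC)cc3)cc(OCc3ccc(OC)cc3)c12 | intermediate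
11 | 2-[4-(benzyloxy)-3-hydroxyphenyl]-5,7-dihydroxy-4H-chromen-4-one (4'-O-benzylluteolin) | O=c1cc(-c2ccc(OCc3ccccc3)c(O)c2)oc2cc(O)cc(O)c12 | intermediate
12 | bis(pyridinium) 4'-O-benzylluteolin 7,3'-disulfate | c1cc[nH+]cc1.c1cc[nH+]cc1.O=c1cc(-c2ccc(OCc3ccccc3)c(OS(=O)(=O)[O-])c2)oc2cc(OS(=O)(=O)[O-])cc(O)c12 | intermediate
13 | disodium 4'-O-benzylluteolin 7,3'-disulfate | [Na+].[Na+].O=c1cc(-c2ccc(OCc3ccccc3)c(OS(=O)(=O)[O-])c2)oc2cc(OS(=O)(=O)[O-])cc(O)c12 | intermediate
14 | disodium luteolin 7,3'-disulfate | [Na+].[Na+].O=c1cc(-c2ccc(O)c(OS(=O)(=O)[O-])c2)oc2cc(OS(=O)(=O)[O-])cc(O)c12 | intermediate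
15 | luteolin 7,3'-disulfate, 5-hydroxy-2-[4-hydroxy-3-(sulfooxy)phenyl]-4-oxo-4H-chromen-7-yl hydrogen sulfate (achiral) | O=c1cc(-c2ccc(O)c(OS(=O)(=O)O)c2)oc2cc(OS(=O)(=O)O)cc(O)c12 | target

Total step count: 7. Longest linear sequence: 7 steps (1 → 15).

**Steps most likely to fail**

Step 4. The second fluoride exchange may stall after the first. Alternatively, the alkoxide may add to C2 and open the pyranone at the temperature the second exchange needs. The fallback is a staged exchange that ends with a hydroxide surrogate.
- It sets out from 9. One equivalent of the sodium alkoxide of 4 in DMF at 0 °C should replace the unhindered para fluoride and give 2-{4-(benzyloxy)-3-[(4-methoxybenzyl)oxy]phenyl}-5-fluoro-7-[(4-methoxybenzyl)oxy]-4H-chromen-4-one F1.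
- The small alkoxide of 2-(methylsulfonyl)ethanol (NaH, DMF, rt) then takes the peri fluoride to give the 5-[2-(methylsulfonyl)ethoxy]flavone F2.
- Under the same base F2 loses methyl vinyl sulfone by E1cB elimination. This leaves 2-{4-(benzyloxy)-3-[(4-methoxybenzyl)oxy]phenyl}-5-hydroxy-7-[(4-methoxybenzyl)oxy]-4H-chromen-4-one F3, and the irreversible elimination pulls the exchange forward.
- TFA/anisole as in step 5 strips the two PMB ethers of F3, and the sequence comes back to the route at 11.
- If the first alkoxide entered at C5 instead, the same operations would still converge on 11.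

Step 3. The enolate may be acylated at oxygen or acylated twice, or the lithium diketonate may fail to close the ring in the same pot. The fallback keeps the two bond formations but separates them and uses a softer acyl donor.
- It sets out from 6 and 5. Acid chloride 6 is converted with 1H-benzotriazole and Et3N (CH2Cl2, 0 °C) into 1-(2,4,6-trifluorobenzoyl)-1H-benzotriazole F4, a reagent class known for clean C-acylation of ketone enolates.
- The lithium enolate of 5 (LiHMDS, 2 equiv, THF, −78 °C) is acylated with F4. After a mildly acidic quench, 1-{4-(benzyloxy)-3-[(4-methoxybenzyl)oxy]phenyl}-3-(2,4,6-trifluorophenyl)propane-1,3-dione F5 is isolated.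
- F5 is cyclised on its own with K2CO3 in DMF at 80 °C, and the sequence comes back to the route at 9.

Step 6. Site control may be lost through partial sulfation of the 5-OH or incomplete reaction at the more hindered O3'. The resulting ionic mixture would be hard to separate. The fallback installs the sulfates as neutral, chromatographable diesters.
- It sets out from 11. 2,2,2-Trichloroethyl chlorosulfate (2.3 equiv), Et3N and DMAP in THF at 0 °C → rt should give 4'-O-benzylluteolin 7,3'-bis(2,2,2-trichloroethyl sulfate) F6, which can be purified on silica and assigned before going on.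
- Pd/C with ammonium formate in MeOH then removes both trichloroethyl groups by reductive fragmentation and the benzyl ether by transfer hydrogenolysis in one operation, giving diammonium luteolin 7,3'-disulfate F7.
- The acidic resin of step 7 converts F7 into the acid form, and the sequence comes back to the route at 15.

**Further compounds**
F1 | step 4 | 2-{4-(benzyloxy)-3-[(4-methoxybenzyl)oxy]phenyl}-5-fluoro-7-[(4-methoxybenzyl)oxy]-4H-chromen-4-one | O=c1cc(-c2ccc(OCc3ccccc3)c(OCc3ccc(OC)cc3)c2)oc2cc(OCc3ccc(OC)cc3)cc(F)c12
F2 | step 4 | 2-{4-(benzyloxy)-3-[(4-methoxybenzyl)oxy]phenyl}-7-[(4-methoxybenzyl)oxy]-5-[2-(methylsulfonyl)ethoxy]-4H-chromen-4-one | O=c1cc(-c2ccc(OCc3ccccc3)c(OCc3ccc(OC)cc3)c2)oc2cc(OCc3ccc(OC)cc3)cc(OCCS(C)(=O)=O)c12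
F3 | step 4 | 2-{4-(benzyloxy)-3-[(4-methoxybenzyl)oxy]phenyl}-5-hydroxy-7-[(4-methoxybenzyl)oxy]-4H-chromen-4-one | O=c1cc(-c2ccc(OCc3ccccc3)c(OCc3ccc(OC)cc3)c2)oc2cc(OCc3ccc(OC)cc3)cc(O)c12
F4 | step 3 | 1-(2,4,6-trifluorobenzoyl)-1H-benzotriazole | O=C(c1c(F)cc(F)cc1F)n1nnc2ccccc21
F5 | step 3 | 1-{4-(benzyloxy)-3-[(4-methoxybenzyl)oxy]phenyl}-3-(2,4,6-trifluorophenyl)propane-1,3-dione | O=C(CC(=O)c1c(F)cc(F)cc1F)c1ccc(OCc2ccccc2)c(OCc2ccc(OC)cc2)c1
F6 | step 6 | 4'-O-benzylluteolin 7,3'-bis(2,2,2-trichloroethyl sulfate) | O=c1cc(-c2ccc(OCc3ccccc3)c(OS(=O)(=O)OCC(Cl)(Cl)Cl)c2)oc2cc(OS(=O)(=O)OCC(Cl)(Cl)Cl)cc(O)c12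
F7 | step 6 | diammonium luteolin 7,3'-disulfate | [NH4+].[NH4+].O=c1cc(-c2ccc(O)c(OS(=O)(=O)[O-])c2)oc2cc(OS(=O)(=O)[O-])cc(O)c12
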